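**Plan**

- Target: 2-heptadecyl-5,7-dihydroxy-6,8-dimethy-4H-chromen-4-one, i.e. 2-heptadecyl-5,7-dihydroxy-6,8-dimethyl-4H-chromen-4-one. Ring A is the benzene ring (C4a, C5, C6, C7, C8, C8a); ring B is the pyranone ring (O1, C2, C3, C4).
- Retrosynthesis: ring B is cut at O1–C2 (cyclodehydration of a 1-aryl-1,3-dione). Ring A is cut at C4a–C5 (Claisen condensation of a 2,4-dimethyl-3,5,7,9-tetraoxo ester stored as a 2-pyrone). The chain is cut at C2–C3, C4–C4a and C8–C8a (three ketone-forming acylations).
- Enabling feature: ring A carries oxygen on C5, C7 and C8a and methyl on C6 and C8, and is mirror-symmetric about the C4a–C7 axis. This is the imprint of a 2,4-dimethyl-3,5-dioxo ester whose C6 closes onto the ester carbon, and the symmetry makes the two ortho oxygens equivalent when ring B closes.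
- Forward: a propionate-derived keto ester supplies C5 to C8 with both methyl groups. Acetyl (C8a, C4a), acetyl (C4, C3) and stearoyl (C2 plus the heptadecyl chain) units are added in turn, the chain being parked as a 4-hydroxy-2-pyrone after the first. Ring A closes next, ring B last.
- Stereochemistry: the target has no stereocentre; every sp3 centre met on the way is uncontrolled and ends as an sp2 carbon.

Key step: step 6

Remark: enolizable compounds are named and drawn in one tautomeric form; the open-chain ester of step 6 exists in the flask as a magnesium enolate chelate and is listed as the neutral ester.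

**Route**

Step 1
Reactants: 1 ethyl 2-methyl-3-oxopentanoate (racemic); 2 N-methoxy-N-methylacetamide
Product: 3 ethyl 2,4-dimethyl-3,5-dioxohexanoate (mixture of epimers)
Conditions: LiN(iPr)2 (2.2 equiv), THF, −78 to 0 °C; then 2, −78 °C to rt; 1 M HCl
Reagents that add atoms: none
Why: γ-Acylation of the β-keto ester 1,3-dianion takes place at the more basic C4 carbanion and, as a Weinreb ketone synthesis, stops after one acetyl transfer because the ketone is unveiled only on quench; the new C4 centre forms without control and is erased in step 2.

Step 2
Reactants: 3 ethyl 2,4-dimethyl-3,5-dioxohexanoate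
Product: 4 4-hydroxy-3,5,6-trimethyl-2H-pyran-2-one
Conditions: DBU (1.5 equiv), toluene, 80 °C; then 1 M HCl
Reagents that add atoms: none
Why: Base-mediated lactonization of a 3,5-dioxo ester, in which the C5 enolate oxygen attacks the ester carbonyl in a 6-exo-trig acyl substitution, ethanol leaves and both sp3 centres of 3 vanish in the stable 4-hydroxy-2-pyrone.

Step 3
Reactants: 4 4-hydroxy-3,5,6-trimethyl-2H-pyran-2-one; 2 N-methoxy-N-methylacetamide
Product: 5 4-hydroxy-3,5-dimethyl-6-(2-oxopropyl)-2H-pyran-2-one
Conditions: LiN(iPr)2 (2.3 equiv), THF, −78 °C; then 2, −78 to 0 °C; 1 M HCl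
Reagents that add atoms: none
Why: Lateral metalation and acylation of a 4-hydroxy-6-methyl-2-pyrone dianion, in which the 6-methyl group is the only carbon whose anion is delocalized through the ring onto the lactone carbonyl and this vinylogous carbanion takes up exactly one acetyl group from the Weinreb amide.

Step 4
Reactants: 6 methyl stearate
Product: 7 N-methoxy-N-methyloctadecanamide
Conditions: MeNH(OMe)·HCl (1.5 equiv), iPrMgCl (3.0 equiv), THF, −20 to 0 °C; 1 M HCl
Reagents that add atoms: N,O-dimethylhydroxylamine hydrochloride, CNOC.Cl
Why: Direct aminolysis of an ester to its Weinreb amide by the chloromagnesium amide of N,O-dimethylhydroxylamine, a nucleophilic acyl substitution that outruns enolization of the ester and cannot over-add.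

Step 5
Reactants: 5 4-hydroxy-3,5-dimethyl-6-(2-oxopropyl)-2H-pyran-2-one; 7 N-methoxy-N-methyloctadecanamide
Product: 8 6-(2,4-dioxohenicosyl)-4-hydroxy-3,5-dimethyl-2H-pyran-2-one
Conditions: LiN(iPr)2 (3.3 equiv), THF, −78 to 0 °C; then 7 (1.1 equiv), −78 to 0 °C; 1 M HCl
Reagents that add atoms: none
Why: Terminal acylation of a β-dicarbonyl polyanion, in which base removes in turn the 4-OH proton, one proton of the doubly activated ring-CH2-CO methylene and one of the terminal methyl group, and the last-formed, least stabilized terminal carbanion attacks the Weinreb amide, whose use prevents over-addition and proton transfer from the new 1,3-dione.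

Step 6
Reactants: 8 6-(2,4-dioxohenicosyl)-4-hydroxy-3,5-dimethyl-2H-pyran-2-one
Product: 10 1-(2,4,6-trihydroxy-3,5-dimethylphenyl)icosane-1,3-dione, via tetraketo methyl ester 9 (not isolated)
Conditions: Mg(OMe)2 (6 equiv), degassed MeOH, reflux, Ar; then cold 1 M HCl
Reagents that add atoms: none
Why: Methoxide adds to the lactone carbonyl of 8 and opens the ring to tetraketo ester 9, held as a magnesium polyenolate chelate, whose C6 methylene (the former ring-CH2, flanked by the 5- and 7-ketones) attacks the ester carbonyl C1; loss of methoxide and enolization of the resulting cyclohexanetrione should give the aromatic ring irreversibly. The closest known reaction is the Mg(OMe)2-induced Claisen-type recyclization of 4-hydroxy-6-(2-oxoalkyl)-2-pyrones and of 3,5,7-trioxo esters to acylphloroglucinols. Ring A closes in a 6-exo-trig intramolecular Claisen condensation that forms the bond which becomes C4a–C5 of the chromone. No stereocentre is created, and the two epimerizable methyl-bearing carbons of 9 become the aromatic C6 and C8. The step needs Claisen folding (C6 onto C1) in preference to aldol folding (C8 onto the C3 ketone, which would lead to a resorcinol): the C3 ketone lies between two methyl-substituted carbons and is hindered, magnesium chelation of the 5,7-dione unit holds C6 near the ester, and an aldol by the ester α-carbon C2 would give a quaternary centre that cannot aromatize and so reverts.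

Step 7
Reactants: 10 1-(2,4,6-trihydroxy-3,5-dimethylphenyl)icosane-1,3-dione
Product: 12 2-heptadecyl-5,7-dihydroxy-6,8-dimethyl-4H-chromen-4-one (target), via 2-hydroxychromanone hemiketal 11 (not isolated)
Conditions: 12 M HCl (catalytic), AcOH, 90 °C
Reagents that add atoms: none
Why: Acid-catalysed cyclodehydration of a 1-(2-hydroxyaryl)-1,3-dione, the closing stage of the Baker–Venkataraman chromone synthesis, in which an ortho hydroxyl adds to the C3 ketone (6-exo-trig) to give hemiketal 11, whose racemic centre disappears on loss of water, and because the two ortho hydroxyls of ring A are equivalent by symmetry only one chromone can form.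

**Compound list**

1 | ethyl 2-methyl-3-oxopentanoate (racemic) | CCOC(=O)C(C)C(=O)CC | starting material
2 | N-methoxy-N-methylacetamide | CON(C)C(C)=O | starting material
3 | ethyl 2,4-dimethyl-3,5-dioxohexanoate (mixture of epimers and enol forms) | CCOC(=O)C(C)C(=O)C(C)C(C)=O | intermediate
4 | 4-hydroxy-3,5,6-trimethyl-2H-pyran-2-one | Cc1oc(=O)c(C)c(O)c1C | intermediate
5 | 4-hydroxy-3,5-dimethyl-6-(2-oxopropyl)-2H-pyran-2-one | CC(=O)Cc1oc(=O)c(C)c(O)c1C | intermediate
6 | methyl stearate (methyl octadecanoate) | CCCCCCCCCCCCCCCCCC(=O)OC | starting material
7 | N-methoxy-N-methyloctadecanamide | CCCCCCCCCCCCCCCCCC(=O)N(C)OC | intermediate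
8 | 6-(2,4-dioxohenicosyl)-4-hydroxy-3,5-dimethyl-2H-pyran-2-one | CCCCCCCCCCCCCCCCCC(=O)CC(=O)Cc1oc(=O)c(C)c(O)c1C | intermediate
9 | methyl 2,4-dimethyl-3,5,7,9-tetraoxohexacosanoate (magnesium chelate in the flask; mixture of epimers; not isolated) | CCCCCCCCCCCCCCCCCC(=O)CC(=O)CC(=O)C(C)C(=O)C(C)C(=O)OC | intermediate
10 | 1-(2,4,6-trihydroxy-3,5-dimethylphenyl)icosane-1,3-dione | CCCCCCCCCCCCCCCCCC(=O)CC(=O)c1c(O)c(C)c(O)c(C)c1O | intermediate
11 | 2-heptadecyl-2,5,7-trihydroxy-6,8-dimethyl-2,3-dihydro-4H-chromen-4-one (racemic hemiketal; not isolated) | CCCCCCCCCCCCCCCCCC1(O)CC(=O)c2c(O)c(C)c(O)c(C)c2O1 | intermediate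
12 | 2-heptadecyl-5,7-dihydroxy-6,8-dimethyl-4H-chromen-4-one (CNP0129113.0) | CCCCCCCCCCCCCCCCCc1cc(=O)c2c(O)c(C)c(O)c(C)c2o1 | target

**Step count**

Total step count: 7. Longest linear sequence: 6 steps (steps 1, 2, 3, 5, 6, 7); step 4 is a one-step side branch.

**Steps most likely to fail**

Step 6. The opened chain may fold in the aldol sense, its second acidic methylene (C8) adding to the C3 ketone, or the polyketone chain may be cut by retro-Claisen methanolysis before ring A closes. The fallback sets out from 5, whose side chain has a single ketone and therefore no second acidic methylene, and moves the stearoyl transfer behind the ring closure. Mg(OMe)2 in refluxing MeOH should open 5 to methyl 2,4-dimethyl-3,5,7-trioxooctanoate F1 (not isolated), which should close by the same carbon-onto-ester Claisen condensation to 1-(2,4,6-trihydroxy-3,5-dimethylphenyl)ethan-1-one F2. Exhaustive deprotonation of F2 with LiN(SiMe3)2 (5 equiv) in THF at −78 °C, followed by C-acylation of the methyl ketone enolate with amide 7 (the direct one-flask variant of the Baker–Venkataraman diketone synthesis), should then give 10, where the route resumes at step 7.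

Step 5. The terminal carbanion may act as a base toward the α-methylene of amide 7 instead of attacking its carbonyl, and the trilithio species may aggregate and react sluggishly, so that 5 is simply returned. The fallback sets out from 5 and replaces the acyl transfer by an aldol addition and an oxidation. The same trianion (LiN(iPr)2, THF, −78 °C) should add to commercial octadecanal faster than it deprotonates it, giving racemic 4-hydroxy-6-(4-hydroxy-2-oxohenicosyl)-3,5-dimethyl-2H-pyran-2-one F3. Oxidation of the secondary alcohol with Dess–Martin periodinane in CH2Cl2 should then give 8, rejoining the route before step 6.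

Step 3. Lateral deprotonation may be incomplete, or the dianion may be acylated on oxygen or quenched by proton transfer from 2. The fallback sets out from 4 and likewise trades the acylation for an addition and an oxidation. The dianion of 4 should add to acetaldehyde to give racemic 4-hydroxy-6-(2-hydroxypropyl)-3,5-dimethyl-2H-pyran-2-one F4, and Dess–Martin oxidation in CH2Cl2 should convert F4 into 5, rejoining the route before step 5.

Further compounds
F1 | step 6 | methyl 2,4-dimethyl-3,5,7-trioxooctanoate (mixture of epimers; not isolated) | CC(=O)CC(=O)C(C)C(=O)C(C)C(=O)OC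
F2 | step 6 | 1-(2,4,6-trihydroxy-3,5-dimethylphenyl)ethan-1-one | CC(=O)c1c(O)c(C)c(O)c(C)c1O
F3 | step 5 | 4-hydroxy-6-(4-hydroxy-2-oxohenicosyl)-3,5-dimethyl-2H-pyran-2-one (racemic) | CCCCCCCCCCCCCCCCCC(O)CC(=O)Cc1oc(=O)c(C)c(O)c1C
F4 | step 3 | 4-hydroxy-6-(2-hydroxypropyl)-3,5-dimethyl-2H-pyran-2-one (racemic) | CC(O)Cc1oc(=O)c(C)c(O)c1C
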